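## Retrosynthetic overview

1. The ring B aryl ketone is the last C–C bond. It comes from an aryllithium and a bridged lactone, a temporary ring that ties the C3 oxygen to the acetic arm on C5.
2. The C3 carbinol comes from hydride attack on the open face of a cis-2,5-disubstituted oxolan-3-one. The C2–H comes from loss of a temporary ester at C2.
3. Key disconnection: the ring A CH2–C2 bond and the O1–C2 bond are both made at one carbon. An acyclic δ-hydroxy-α-diazo-β-keto ester reacts with vanillyl alcohol. The diazo ester comes from a chiral-pool glutarate half ester (source of C5) and a malonate half ester.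
4. Enabling feature: C2 lies between ring oxygen O1 and carbinol carbon C3. With C3 raised to the ketone, C2 is a diazo/carbene carbon that first accepts the C5 hydroxyl and then, as the enol carbon of the ring-closed β-keto ester, acts as a donor. Ring A carries its OH para to the benzylic CH2, so vanillyl alcohol delivers that carbon as a p-quinone methide. Two natural acceptor carbons are joined by reversing the polarity of C2.
5. Ring order: rings A and B are bought. The oxolane ring forms in step 4. The temporary lactone ring closes in step 6 and opens in step 7.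

Key step: step 4

Assumption: the oxolane locants used here are O1, C2 (carries the ring A benzyl group), C3 (carbinol), C4 and C5 (carries the aroylmethyl chain). Read this way the target is (2R,3R,5R) with all three substituents on one face. The four starting materials are taken as commercial.

## Route

Step 1
Reactants: 1 (3R)-3-[(tert-butyldimethylsilyl)oxy]-5-methoxy-5-oxopentanoic acid; 2 3-(benzyloxy)-3-oxopropanoic acid (monobenzyl malonate)
Product: 4 1-benzyl 7-methyl (5R)-5-[(tert-butyldimethylsilyl)oxy]-3-oxoheptanedioate, via acyl imidazolide 3 (not isolated)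
Conditions: CDI, THF, rt; then 2, MgCl2, Et3N, MeCN, rt to 40 °C; aq. citric acid work-up
Reagents that add atoms: none
Why: Masamune–Brooks homologation, in which the magnesium enolate of the malonate half ester is C-acylated by 3 and loses CO2, adds under near-neutral conditions the carbon that becomes C2 together with its temporary benzyl ester and leaves the methyl ester, the silyl ether and the (R) centre (future C5) untouched.

Step 2
Reactants: 4 1-benzyl 7-methyl (5R)-5-[(tert-butyldimethylsilyl)oxy]-3-oxoheptanedioate
Product: 5 1-benzyl 7-methyl (5R)-5-[(tert-butyldimethylsilyl)oxy]-2-diazo-3-oxoheptanedioate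
Conditions: 4-AcNHC6H4SO2N3, Et3N, MeCN, 0 °C to rt
Reagents that add atoms: 4-acetamidobenzenesulfonyl azide, CC(=O)Nc1ccc(cc1)S(=O)(=O)N=[N+]=[N-]
Why: Regitz diazo transfer to the activated methylene of a β-keto ester is general, places the latent carbene on the future C2 and touches neither the silyl ether nor the stereocentre.

Step 3
Reactants: 5 1-benzyl 7-methyl (5R)-5-[(tert-butyldimethylsilyl)oxy]-2-diazo-3-oxoheptanedioate
Product: 6 1-benzyl 7-methyl (5R)-2-diazo-5-hydroxy-3-oxoheptanedioate
Conditions: 48% aq. HF, MeCN, 0 °C to rt
Reagents that add atoms: none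
Why: Silyl ether cleavage by HF runs under acidic conditions that avoid E1cB loss of the β-oxygen, and the doubly acceptor-stabilised diazo group tolerates the acid, so the hydroxyl that becomes O1 is freed with the (R) centre intact.

Step 4
Reactants: 6 1-benzyl 7-methyl (5R)-2-diazo-5-hydroxy-3-oxoheptanedioate; 7 4-(hydroxymethyl)-2-methoxyphenol (vanillyl alcohol)
Product: 10 benzyl (2S,5R)-2-[(4-hydroxy-3-methoxyphenyl)methyl]-5-(2-methoxy-2-oxoethyl)-3-oxooxolane-2-carboxylate, via oxolanone ester 8 (not isolated), via quinone methide 9 (not isolated)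
Conditions: Rh2(OAc)4 (1 mol %), ClCH2CH2Cl, 60 °C, until N2 evolution ends; same flask: (CF3)2CHOH co-solvent, TsOH·H2O (5 mol %), 7 (1.5 equiv, in portions), 40 °C
Reagents that add atoms: none
Why: Rh2(OAc)4 releases N2 from 6, the electrophilic carbene carbon (future C2) is captured by the C5 hydroxyl and proton transfer in the five-membered oxonium ylide completes a formal O–H insertion to 8, which rests largely as its hydrogen-bonded C2=C3 enol, while TsOH in (CF3)2CHOH reversibly dehydrates 7 to 9 (or its O-protonated benzylic cation), whose exocyclic CH2 is attacked by the enol carbon in a 1,6-conjugate addition that rearomatises ring A to the free guaiacol. The closest known reaction types are the intramolecular rhodium-carbenoid O–H insertion of δ-hydroxy-α-diazo-β-keto esters to 3-oxooxolane-2-carboxylates and the acid-catalysed dehydrative benzylation (1,6-addition) of β-keto esters by p-hydroxybenzyl alcohols through p-quinone methides, here run in relay in one flask. The oxolane ring closes by O1–C2 bond formation, a five-membered closure of the hydroxyl oxygen onto the carbene carbon that meets no intermolecular competitor because 7 is added only after N2 loss and no 1,2-hydride shift because C2 is flanked by two carbonyl groups. C5 is carried over unchanged from 1, and the new quaternary C2 should form mainly by approach of 9 to the enol face opposite the C5 side chain, giving (2S), but this centre is temporary and both epimers converge in step 5. The step needs C2 rather than C4 or oxygen as the nucleophilic site, a single alkylation, and capture of 9 faster than its self-condensation: the temporary ester fixes the enol at C2=C3, leaves only one acidic C–H and makes the ring-closed intermediate a persistent soft nucleophile present in full concentration while 9 is fed only in traces, ether formation from 7 being reversible under the acid. In polarity terms an α-oxygenated carbon and a p-hydroxybenzylic carbon, both natural acceptor sites, are joined because the diazo carbon acts first as acceptor toward oxygen and then, as enol carbon, as donor toward 9.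

Step 5
Reactants: 10 benzyl (2S,5R)-2-[(4-hydroxy-3-methoxyphenyl)methyl]-5-(2-methoxy-2-oxoethyl)-3-oxooxolane-2-carboxylate
Product: 12 methyl 2-[(2R,5R)-5-[(4-hydroxy-3-methoxyphenyl)methyl]-4-oxooxolan-2-yl]acetate, via keto acid 11 (not isolated)
Conditions: H2 (1 atm), 10% Pd/C, EtOAc, rt; filter; PhMe, 60 °C
Reagents that add atoms: none
Why: Hydrogenolysis of the benzyl ester gives a β-keto acid that decarboxylates through its cyclic transition state to the C2=C3 enol, whose ketonisation from the face away from the C5 side chain, reinforced by the thermodynamic preference of the still epimerisable C2 for the 2,5-cis (both pseudo-equatorial) arrangement, should set the benzyl-bearing centre as (R), and any trans epimer can be separated and re-equilibrated with DBU.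

Step 6
Reactants: 12 methyl 2-[(2R,5R)-5-[(4-hydroxy-3-methoxyphenyl)methyl]-4-oxooxolan-2-yl]acetate
Product: 14 (1R,5R,7R)-7-[(4-hydroxy-3-methoxyphenyl)methyl]-2,6-dioxabicyclo[3.2.1]octan-3-one, via hydroxy ester 13 (not isolated)
Conditions: LiBH(s-Bu)3 (L-Selectride, 2.3 equiv), THF, −78 °C; AcOH quench, extractive work-up; crude in PhMe, CSA (10 mol %), 80 °C
Reagents that add atoms: none
Why: In this bulky trialkylborohydride reduction the hydride attacks the ketone face opposite the two cis substituents, so the new hydroxyl is cis to both (3R in oxolane locants), the phenol is only deprotonated and the ester is inert at −78 °C, and the acid-catalysed lactonisation, possible only when the C3 oxygen and the C5 arm are cis, closes the temporary bridged ring and sorts out stereochemical stragglers.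

Step 7
Reactants: 14 (1R,5R,7R)-7-[(4-hydroxy-3-methoxyphenyl)methyl]-2,6-dioxabicyclo[3.2.1]octan-3-one; 15 1-(benzyloxy)-4-bromo-2-methoxybenzene
Product: 17 1-[4-(benzyloxy)-3-methoxyphenyl]-2-[(2R,4R,5R)-4-hydroxy-5-[(4-hydroxy-3-methoxyphenyl)methyl]oxolan-2-yl]ethan-1-one, via aryllithium 16 (not isolated)
Conditions: 15 (2.2 equiv), n-BuLi (2.2 equiv), THF, −78 °C; then 14 in THF, −78 °C; AcOH quench at −78 °C
Reagents that add atoms: none
Why: After bromine–lithium exchange the first equivalent of aryllithium deprotonates the phenol and the second adds to the lactone and stops at the lithium hemiketal, as in aryl C-glycoside synthesis from lactones, so the cold acidic quench releases the aryl ketone and the C3 hydroxyl without exposing the β-alkoxy ketone to base and thus without retro-oxa-Michael epimerisation at C5.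

Step 8
Reactants: 17 1-[4-(benzyloxy)-3-methoxyphenyl]-2-[(2R,4R,5R)-4-hydroxy-5-[(4-hydroxy-3-methoxyphenyl)methyl]oxolan-2-yl]ethan-1-one
Product: 18 renealtin A, 1-(4-hydroxy-3-methoxyphenyl)-2-[(2R,4R,5R)-4-hydroxy-5-[(4-hydroxy-3-methoxyphenyl)methyl]oxolan-2-yl]ethan-1-one
Conditions: H2 (1 atm), 10% Pd/C, EtOAc, rt
Reagents that add atoms: none
Why: Hydrogenolysis of the aryl benzyl ether is fast at atmospheric pressure, whereas the electron-rich aryl ketone and the non-benzylic oxolane C–O bonds are not attacked, and the neutral medium leaves all three stereocentres untouched.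

## Compound list

1 | (3R)-3-[(tert-butyldimethylsilyl)oxy]-5-methoxy-5-oxopentanoic acid | COC(=O)C[C@H](O[Si](C)(C)C(C)(C)C)CC(=O)O | starting material
2 | 3-(benzyloxy)-3-oxopropanoic acid | O=C(O)CC(=O)OCc1ccccc1 | starting material
3 | methyl (3R)-3-[(tert-butyldimethylsilyl)oxy]-5-(imidazol-1-yl)-5-oxopentanoate | COC(=O)C[C@H](O[Si](C)(C)C(C)(C)C)CC(=O)n1ccnc1 | intermediate
4 | 1-benzyl 7-methyl (5R)-5-[(tert-butyldimethylsilyl)oxy]-3-oxoheptanedioate | COC(=O)C[C@H](O[Si](C)(C)C(C)(C)C)CC(=O)CC(=O)OCc1ccccc1 | intermediate
5 | 1-benzyl 7-methyl (5R)-5-[(tert-butyldimethylsilyl)oxy]-2-diazo-3-oxoheptanedioate | COC(=O)C[C@H](O[Si](C)(C)C(C)(C)C)CC(=O)C(=[N+]=[N-])C(=O)OCc1ccccc1 | intermediate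
6 | 1-benzyl 7-methyl (5R)-2-diazo-5-hydroxy-3-oxoheptanedioate | COC(=O)C[C@H](O)CC(=O)C(=[N+]=[N-])C(=O)OCc1ccccc1 | intermediate
7 | 4-(hydroxymethyl)-2-methoxyphenol (vanillyl alcohol) | COc1cc(CO)ccc1O | starting material
8 | benzyl (5R)-5-(2-methoxy-2-oxoethyl)-3-oxooxolane-2-carboxylate (C2 labile, keto/enol mixture) | O=C(OCc1ccccc1)C1O[C@@H](CC(=O)OC)CC1=O | intermediate
9 | 2-methoxy-4-methylidenecyclohexa-2,5-dien-1-one | COC1=CC(=C)C=CC1=O | intermediate
10 | benzyl (2S,5R)-2-[(4-hydroxy-3-methoxyphenyl)methyl]-5-(2-methoxy-2-oxoethyl)-3-oxooxolane-2-carboxylate | COc1cc(C[C@]2(C(=O)OCc3ccccc3)O[C@@H](CC(=O)OC)CC2=O)ccc1O | intermediate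
11 | (2S,5R)-2-[(4-hydroxy-3-methoxyphenyl)methyl]-5-(2-methoxy-2-oxoethyl)-3-oxooxolane-2-carboxylic acid | COc1cc(C[C@]2(C(=O)O)O[C@@H](CC(=O)OC)CC2=O)ccc1O | intermediate
12 | methyl 2-[(2R,5R)-5-[(4-hydroxy-3-methoxyphenyl)methyl]-4-oxooxolan-2-yl]acetate | COc1cc(C[C@H]2O[C@@H](CC(=O)OC)CC2=O)ccc1O | intermediate
13 | methyl 2-[(2R,4R,5R)-4-hydroxy-5-[(4-hydroxy-3-methoxyphenyl)methyl]oxolan-2-yl]acetate | COc1cc(C[C@H]2O[C@@H](CC(=O)OC)C[C@H]2O)ccc1O | intermediate
14 | (1R,5R,7R)-7-[(4-hydroxy-3-methoxyphenyl)methyl]-2,6-dioxabicyclo[3.2.1]octan-3-one | COc1cc(C[C@H]2O[C@@H]3C[C@H]2OC(=O)C3)ccc1O | intermediate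
15 | 1-(benzyloxy)-4-bromo-2-methoxybenzene | COc1cc(Br)ccc1OCc1ccccc1 | starting material
16 | [4-(benzyloxy)-3-methoxyphenyl]lithium | COc1cc([Li])ccc1OCc1ccccc1 | intermediate
17 | 1-[4-(benzyloxy)-3-methoxyphenyl]-2-[(2R,4R,5R)-4-hydroxy-5-[(4-hydroxy-3-methoxyphenyl)methyl]oxolan-2-yl]ethan-1-one | COc1cc(C[C@H]2O[C@@H](CC(=O)c3ccc(OCc4ccccc4)c(OC)c3)C[C@H]2O)ccc1O | intermediate
18 | renealtin A | COc1cc(C[C@H]2O[C@@H](CC(=O)c3ccc(O)c(OC)c3)C[C@H]2O)ccc1O | target

## Step count and risks

Total step count: 8. Longest linear sequence: 8 steps (1 to 18).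

**Step 4.** Self-condensation of the quinone methide and slow ionisation of the primary benzylic alcohol may outrun C-alkylation at the hindered tertiary enol carbon. The fallback sets out from 6 and comes back at 12. Ring closure and C–C bond formation are separated, and the electrophile is changed from a quinone methide to an SN2 partner. Compound 6 is cyclised alone with Rh2(OAc)4 and 8 is isolated. Commercial 4-(benzyloxy)-3-methoxybenzyl alcohol is converted with PBr3 (Et2O, 0 °C) into 4-(benzyloxy)-3-methoxybenzyl bromide F1. Classical enolate alkylation of 8 with it (K2CO3, acetone, rt) gives benzyl (2S,5R)-2-{[4-(benzyloxy)-3-methoxyphenyl]methyl}-5-(2-methoxy-2-oxoethyl)-3-oxooxolane-2-carboxylate F2. H2 and Pd/C as in step 5 then cleave both benzyl groups at once and lead through 11 to 12.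

**Step 5.** Weak facial bias in the ketonisation and a small energy gap between the C2 epimers may leave a low share of the 2,5-cis ketone. The fallback sets out from 12, used as its C2 epimer mixture, and comes back at 13. Substrate control is replaced by catalyst control in a dynamic reductive kinetic resolution. A ketoreductase is selected by screening for the (R) benzyl-bearing epimer and for delivery of the (R) carbinol (NADP+, glucose and glucose dehydrogenase for recycling, phosphate buffer pH 8, DMSO co-solvent, 30 °C). It reduces only that epimer, while C2 of the remaining ketone epimerises in the buffer. Compound 13 is then lactonised as in step 6. This fallback makes no compound outside the compound list (none, F0).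

**Step 7.** Enolisation of the lactone by the aryllithium, or early collapse of the lithium hemiketal followed by a second addition, may erode the ketone. The fallback sets out from 14 and comes back at 17. The acyl transfer is moved to a chelate-stabilised Weinreb ketone synthesis. Compound 14 is opened with MeNH(OMe)·HCl and i-PrMgCl (THF, −20 °C) to 2-[(2R,4R,5R)-4-hydroxy-5-[(4-hydroxy-3-methoxyphenyl)methyl]oxolan-2-yl]-N-methoxy-N-methylacetamide F3. This is treated at −78 °C with excess 16, two equivalents being consumed by the two OH groups, and quenched cold with AcOH to give 17.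

## Further compounds

F1 | step 4 | 4-(benzyloxy)-3-methoxybenzyl bromide | COc1cc(CBr)ccc1OCc1ccccc1
F2 | step 4 | benzyl (2S,5R)-2-{[4-(benzyloxy)-3-methoxyphenyl]methyl}-5-(2-methoxy-2-oxoethyl)-3-oxooxolane-2-carboxylate | COc1cc(C[C@]2(C(=O)OCc3ccccc3)O[C@@H](CC(=O)OC)CC2=O)ccc1OCc1ccccc1
F0 | step 5 | none | none
F3 | step 7 | 2-[(2R,4R,5R)-4-hydroxy-5-[(4-hydroxy-3-methoxyphenyl)methyl]oxolan-2-yl]-N-methoxy-N-methylacetamide | COc1cc(C[C@H]2O[C@@H](CC(=O)N(C)OC)C[C@H]2O)ccc1O
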